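**Retrosynthetic overview**

- Target numbering used here: C1 is the acyl-bearing tertiary carbinol, C2 the CH(OH), C3=C4 the alkene, C5 the CH(OAc). The target is reached by enzymatic removal of one of the two enantiotopic acetates of a meso diacetate ketone, in which the three ring oxygens are all-trans.
- That meso diacetate comes, by Luche reduction, acetylation, desilylation and oxidation, from a racemic trans-4,5-dihydroxy-5-(1-silyloxytridecyl)cyclopent-2-enone; both antipodes converge on the meso compound.
- The cyclopentenone is made by photochemical ring contraction of 3-(1-silyloxytridecyl)-4H-pyran-4-one in water. The C2–C3 bond of the cyclopentene is formed between the two carbons that flank the pyranone oxygen; the ring oxygen becomes the C2 hydroxyl, water becomes the trans C1 hydroxyl, and the pyranone carbonyl becomes the C5 oxygen.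
- Enabling feature: in the target ring the secondary carbinol C2 lies between alkene carbon C3 and tertiary carbinol C1 (hydroxyls trans), with oxygen on C5. This O–C2/C3=C4/C5–O/C1–OH array is the hydrated, ring-contracted image of a 4-pyranone, whose O1 is flanked by C2 and C6 of a cross-conjugated dienone.
- The pyranone comes from 4H-pyran-4-one by bromination, Nozaki–Hiyama–Kishi coupling with tridecanal and silylation. Ring order: the only ring, the cyclopentene, is made in step 4 from the commercial six-membered pyranone ring.

Key step: step 4

Remark on the chemistry: all intermediates between the aldehyde coupling and the meso diacetate are racemic (the photoproduct is also a pair of epimers at the silyloxy carbon). Their SMILES show one ring enantiomer and leave the side-chain carbinol centre open, because that centre is erased by the oxidation and both ring antipodes converge on the meso diacetate.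

**Route**

Step 1
Reactants: 1 4H-pyran-4-one
Product: 3 3-bromo-4H-pyran-4-one, via trans-2,3-dibromo-2,3-dihydropyran-4-one 2 (not isolated)
Conditions: Br2 (1.0 equiv), CH2Cl2, 0 °C; then Et3N, 0 °C to rt
Reagents that add atoms: bromine (BrBr)
Why: Electrophilic addition of bromine to the enol-ether C2=C3 bond followed by base-induced E1cB loss of HBr (α-bromination of a vinylogous ester by addition–elimination) should give the 3-bromide, one equivalent of Br2 limiting 3,5-dibromination; no stereocentre remains.

Step 2
Reactants: 3 3-bromo-4H-pyran-4-one; 4 tridecanal
Product: 5 racemic 3-(1-hydroxytridecyl)-4H-pyran-4-one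
Conditions: CrCl2 (4 equiv), NiCl2 (2 mol %), DMF, rt
Reagents that add atoms: none
Why: Nozaki–Hiyama–Kishi coupling, in which zerovalent nickel inserts into the activated C–Br bond and the vinyl species of trivalent chromium adds chemoselectively to the aldehyde without attacking the vinylogous-ester carbonyl or opening the ring; the new carbinol centre forms as a racemate, which is acceptable because it becomes the ketone in step 8.

Step 3
Reactants: 5 racemic 3-(1-hydroxytridecyl)-4H-pyran-4-one
Product: 6 racemic 3-[1-(tert-butyldimethylsilyloxy)tridecyl]-4H-pyran-4-one
Conditions: TBSCl, imidazole, DMF, rt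
Reagents that add atoms: tert-butyldimethylsilyl chloride, TBSCl (CC(C)(C)[Si](C)(C)Cl)
Why: Imidazole-promoted silyl ether formation masks the side-chain oxygen so that it stays distinguishable from the two ring hydroxyls that appear in steps 4 and 5.

Step 4
Reactants: 6 racemic 3-[1-(tert-butyldimethylsilyloxy)tridecyl]-4H-pyran-4-one
Product: 8 racemic trans-4,5-dihydroxy-5-[1-(tert-butyldimethylsilyloxy)tridecyl]cyclopent-2-en-1-one, via epoxy oxyallyl zwitterion 7 (not isolated)
Conditions: hν (254 nm, quartz immersion well or flow coil), MeCN/H2O 3:1, 2 mM, Ar, 20 °C
Reagents that add atoms: water (O)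
Why: Excitation of the cross-conjugated pyranone (π,π*) should trigger a disrotatory 4π electrocyclisation that joins the two oxygen-flanking carbons C2 and C6 and gives the 6-oxabicyclo[3.1.0]hexenyl oxyallyl zwitterion 7; water then adds to the alkyl-bearing oxyallyl terminus and the enolate so formed opens the epoxide by β-elimination, leaving the former ring oxygen as the secondary hydroxyl next to the new C–C bond. The closest known reaction type is the photochemical ring contraction of alkyl-substituted 4-pyranones in hydroxylic solvents to trans-4-hydroxy-5-alkoxy(hydroxy)cyclopent-2-enones, the heterocyclic counterpart of the cross-conjugated dienone photorearrangement. The cyclopentene is closed by a transannular electrocyclic C–C bond formation inside the six-membered ring (a ring contraction in which the bicyclic epoxide is only a relay), not by a chain cyclisation. The tertiary carbinol centre is set by attack of water on the face of the oxyallyl cation opposite to the epoxide bridge and the secondary carbinol keeps the bridge oxygen, so the two hydroxyls are trans by mechanism; the absolute sense is not controlled (racemate, both epimers at the silyloxy carbon), which steps 5 to 9 absorb. The step needs regioselective capture at the substituted terminus and capture faster than rearrangement to a 2-pyranone: the side chain makes C3 the only alkyl-stabilised cationic terminus (capture of unsymmetrical allyl-type cations by water favours the more substituted end), and the dilute aqueous medium at 254 nm, where the pyranone absorbs far more strongly than the enone product, should favour capture over rearrangement and secondary photochemistry.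

Step 5
Reactants: 8 racemic trans-4,5-dihydroxy-5-[1-(tert-butyldimethylsilyloxy)tridecyl]cyclopent-2-en-1-one
Product: 9 racemic all-trans 2-[1-(tert-butyldimethylsilyloxy)tridecyl]cyclopent-4-ene-1,2,3-triol
Conditions: NaBH4, CeCl3·7H2O, MeOH, −78 to −20 °C
Reagents that add atoms: none
Why: Luche 1,2-reduction, in which hydride should add to the carbonyl face that carries only the small tertiary hydroxyl, anti to the bulky silyloxyalkyl branch and to the C4 hydroxyl, so the new carbinol is cis to the C4 hydroxyl and trans to the tertiary one and all stereoisomers of 8 converge on one racemic triol.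

Step 6
Reactants: 9 racemic all-trans 2-[1-(tert-butyldimethylsilyloxy)tridecyl]cyclopent-4-ene-1,2,3-triol
Product: 10 racemic 2-hydroxy-2-[1-(tert-butyldimethylsilyloxy)tridecyl]cyclopent-4-ene-1,3-diyl diacetate
Conditions: Ac2O, pyridine, 4-(dimethylamino)pyridine (cat.), CH2Cl2, 0 °C to rt
Reagents that add atoms: acetic anhydride (CC(=O)OC(C)=O)
Why: Nucleophile-catalysed acylation should esterify the two secondary allylic hydroxyls while the tertiary hydroxyl, buried between three branched carbons, stays free; the acetates protect these positions in steps 7 and 8 and one of them is kept in the target.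

Step 7
Reactants: 10 racemic 2-hydroxy-2-[1-(tert-butyldimethylsilyloxy)tridecyl]cyclopent-4-ene-1,3-diyl diacetate
Product: 11 racemic 2-hydroxy-2-(1-hydroxytridecyl)cyclopent-4-ene-1,3-diyl diacetate
Conditions: HF·pyridine, pyridine, THF, 0 °C to rt
Reagents that add atoms: none
Why: Fluoride-driven desilylation under buffered, non-basic conditions should free the side-chain alcohol without cleaving or shifting the acetates.

Step 8
Reactants: 11 racemic 2-hydroxy-2-(1-hydroxytridecyl)cyclopent-4-ene-1,3-diyl diacetate
Product: 12 meso 2-hydroxy-2-tridecanoylcyclopent-4-ene-1,3-diyl diacetate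
Conditions: IBX (2-iodoxybenzoic acid), DMSO, rt
Reagents that add atoms: none
Why: Hypervalent-iodine oxidation of the only secondary alcohol should give the α-hydroxy ketone without glycol cleavage, the tertiary hydroxyl and allylic acetates being inert and the fully substituted α-carbon excluding elimination; erasing the side-chain stereocentre turns the racemate into a single meso compound.

Step 9
Reactants: 12 meso 2-hydroxy-2-tridecanoylcyclopent-4-ene-1,3-diyl diacetate
Product: 13 (1S,4R,5S)-4,5-dihydroxy-5-tridecanoylcyclopent-2-en-1-yl acetate
Conditions: Burkholderia cepacia lipase, 0.1 M KH2PO4/K2HPO4 buffer pH 7.0, MTBE (biphasic), 25 °C, stopped after one equivalent of acid is released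
Reagents that add atoms: none
Why: Hydrolase-catalysed desymmetrisation of a meso cis-1,3-diacetate (enantiotopic-group-selective ester hydrolysis, as practised on meso cyclopent-4-ene-1,3-diyl diacetates) creates no stereocentre but should remove the acetate from the R-configured carbinol carbon, the one expected from the usual lipase preference for secondary esters when the fully substituted ring carbon acts as the large and the alkene CH as the medium substituent, which fixes the absolute configuration as 1S,4R,5S; neutral pH suppresses 1,3-acyl migration.

**Compound list**

1 | 4H-pyran-4-one | O=C1C=COC=C1 | starting material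
2 | trans-2,3-dibromo-2,3-dihydro-4H-pyran-4-one (racemic, formed in the flask) | O=C1C=CO[C@H](Br)[C@H]1Br | intermediate
3 | 3-bromo-4H-pyran-4-one | O=C1C=COC=C1Br | intermediate
4 | tridecanal | CCCCCCCCCCCCC=O | starting material
5 | 3-(1-hydroxytridecyl)-4H-pyran-4-one (racemic) | O=C1C=COC=C1C(O)CCCCCCCCCCCC | intermediate
6 | 3-[1-(tert-butyldimethylsilyloxy)tridecyl]-4H-pyran-4-one (racemic) | O=C1C=COC=C1C(O[Si](C)(C)C(C)(C)C)CCCCCCCCCCCC | intermediate
7 | 2-[1-(tert-butyldimethylsilyloxy)tridecyl]-6-oxabicyclo[3.1.0]hex-3-en-2-ylium-3-olate, cis-fused epoxy oxyallyl zwitterion (racemic, formed in the flask) | [O-]C1=C[C@H]2O[C@H]2[C+]1C(O[Si](C)(C)C(C)(C)C)CCCCCCCCCCCC | intermediate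
8 | trans-4,5-dihydroxy-5-[1-(tert-butyldimethylsilyloxy)tridecyl]cyclopent-2-en-1-one; 4-OH trans to 5-OH and cis to the side chain (racemic, both epimers at the silyloxy carbon) | CCCCCCCCCCCCC(O[Si](C)(C)C(C)(C)C)[C@]1(O)[C@H](O)C=CC1=O | intermediate
9 | all-trans 2-[1-(tert-butyldimethylsilyloxy)tridecyl]cyclopent-4-ene-1,2,3-triol; 1-OH and 3-OH cis to each other and to the side chain, 2-OH trans to both (racemic) | CCCCCCCCCCCCC(O[Si](C)(C)C(C)(C)C)[C@]1(O)[C@H](O)C=C[C@@H]1O | intermediate
10 | 2-hydroxy-2-[1-(tert-butyldimethylsilyloxy)tridecyl]cyclopent-4-ene-1,3-diyl diacetate; acetoxy groups cis to each other, trans to the tertiary OH (racemic) | CCCCCCCCCCCCC(O[Si](C)(C)C(C)(C)C)[C@]1(O)[C@H](OC(C)=O)C=C[C@@H]1OC(C)=O | intermediate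
11 | 2-hydroxy-2-(1-hydroxytridecyl)cyclopent-4-ene-1,3-diyl diacetate; same ring configuration as 10 (racemic) | CCCCCCCCCCCCC(O)[C@]1(O)[C@H](OC(C)=O)C=C[C@@H]1OC(C)=O | intermediate
12 | meso 2-hydroxy-2-tridecanoylcyclopent-4-ene-1,3-diyl diacetate; acetoxy groups cis to each other and to the acyl group, trans to the tertiary OH | CCCCCCCCCCCCC(=O)[C@]1(O)[C@H](OC(C)=O)C=C[C@@H]1OC(C)=O | intermediate
13 | (1S,4R,5S)-4,5-dihydroxy-5-tridecanoylcyclopent-2-en-1-yl acetate | CCCCCCCCCCCCC(=O)[C@]1(O)[C@H](O)C=C[C@@H]1OC(C)=O | target

**Step count and risks**

Total step count: 9.
Longest linear sequence: 9 steps (1 to 13).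

Steps most likely to fail:

1. Step 4 (photochemical ring contraction). The zwitterion may be captured by water at the unsubstituted terminus, may rearrange to a 2-pyranone before capture because only one alkyl group stabilises it, or the enone may be consumed by secondary photochemistry.
 Fallback (no photochemical ring contraction), from 4 to 11: condensation of tridecanal 4 with cyclopentadiene (pyrrolidine, MeOH, 0 °C) should give 6-dodecylfulvene F1. Dye-sensitised photooxygenation (O2, rose bengal, visible light, MeOH/CH2Cl2, −78 °C) adds singlet oxygen across the ring diene to give the bicyclic endoperoxide F2, which is reduced in the same flask with thiourea to racemic cis-2-tridecylidenecyclopent-4-ene-1,3-diol F3. Acetylation (Ac2O, pyridine) gives the racemic diacetate F4. Dihydroxylation (OsO4 cat., N-methylmorpholine N-oxide, acetone/H2O) of the trisubstituted exocyclic alkene from the face opposite to the two acetoxy groups should place the tertiary hydroxyl trans to both acetates and give 11, where the route continues with steps 8 and 9.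

2. Step 9 (enzymatic desymmetrisation). Turnover may be slow because both esters flank a fully substituted carbon, the enzyme may prefer the other enantiotopic acetate (its large/medium assignment is not secure for two ring substituents), hydrolysis may run on to the diol, or acyl migration may erode the enantiomeric purity.
 Fallback, from 12 to 13: mild transesterification (K2CO3 cat., MeOH, 0 °C) removes both acetates to give the meso diol ketone F5. The desymmetrisation is then run in the acylation direction (lipase, vinyl acetate, MTBE, rt). The same enzyme acetylates the hydroxyl whose ester it would hydrolyse, so the mirror-image outcome of the hydrolysis mode becomes available, and a wider set of lipases and chiral acyl-transfer catalysts can be screened on the diol. This gives 13 directly.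

3. Step 2 (Nozaki–Hiyama–Kishi coupling). Oxidative addition into the vinyl bromide may be sluggish, or reductive loss of bromine and aldehyde reduction may outrun the coupling.
 Fallback, from 4 to 6: the lithium enolate of commercial 2,3-dihydro-4H-pyran-4-one (LiN(iPr)2, THF, −78 °C) is added to tridecanal 4 to give the aldol adduct 3-(1-hydroxytridecyl)-2,3-dihydro-4H-pyran-4-one F6. Silylation (TBSOTf, 2,6-lutidine, CH2Cl2, −78 °C) gives the silyl ether F7. Dehydrogenation of the C2–C3 bond with IBX (2-iodoxybenzoic acid) in DMSO at 70 °C should give pyranone 6.

Further compounds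
F1 | step 4 | 6-dodecylfulvene (5-tridecylidenecyclopenta-1,3-diene) | CCCCCCCCCCCCC=C1C=CC=C1
F2 | step 4 | 7-tridecylidene-2,3-dioxabicyclo[2.2.1]hept-5-ene (racemic endoperoxide) | CCCCCCCCCCCCC=C1[C@H]2C=C[C@@H]1OO2
F3 | step 4 | racemic cis-2-tridecylidenecyclopent-4-ene-1,3-diol | CCCCCCCCCCCCC=C1[C@H](O)C=C[C@@H]1O
F4 | step 4 | racemic cis-2-tridecylidenecyclopent-4-ene-1,3-diyl diacetate | CCCCCCCCCCCCC=C1[C@H](OC(C)=O)C=C[C@@H]1OC(C)=O
F5 | step 9 | meso 1-(all-trans-1,2,5-trihydroxycyclopent-3-en-1-yl)tridecan-1-one | CCCCCCCCCCCCC(=O)[C@]1(O)[C@H](O)C=C[C@@H]1O
F6 | step 2 | 3-(1-hydroxytridecyl)-2,3-dihydro-4H-pyran-4-one (mixture of diastereomers, racemic) | O=C1C=COCC1C(O)CCCCCCCCCCCC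
F7 | step 2 | 3-[1-(tert-butyldimethylsilyloxy)tridecyl]-2,3-dihydro-4H-pyran-4-one (mixture of diastereomers, racemic) | O=C1C=COCC1C(O[Si](C)(C)C(C)(C)C)CCCCCCCCCCCC
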